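A direct plan would build ring A first, as the cyclohexenone A1, by an organocatalytic Robinson-type annulation,
would attach a silyl-protected hydroxyalkyne at C5 by copper-catalysed SN2′ substitution of the derived allylic phosphate,
and would close ring B from the alkynal A2 by a rhodium-catalysed hydroacylation to the bicyclic enone A3.
Dihydroxylation to A4, oxidation, acetylation, reduction and esterification with a separately made, protected chlorohydrin acid would follow.
Its weakest steps would be the allylic alkynylation, which would have to create C5 at a neopentyl carbon beside the quaternary C10 with unproven regio- and facial control;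
the 6-endo hydroacylation, for which 5-alkynals would be expected to prefer 5-exo closure or decarbonylation;
and the C3 correction, since cis-dihydroxylation would give the 3α,4α-diol A4 and two redox steps would be spent on inverting one centre.

The route rests on a thermal intramolecular Diels–Alder reaction of an acyclic triene in which a 2-silyloxydiene (C2–C5) and an isopropenyl dienophile (C10=C1) are linked by the future ring B atoms C6–C9 (eudesmane numbering). One step forms C1–C2 and C5–C10, closes rings A and B together and sets the trans A/B fusion at the quaternary C10, relayed from a temporary C8 silyloxy stereocentre. It exploits the vicinal C3/C4 oxygen pair of ring A: the adduct is the C3=C4 silyl enol ether, which one syn hydroboration turns into the 3β,4α-trans diol. Allylic alkynylation, hydroacylation and C3 inversion have no counterpart.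

Key step: step 6

Remark: ring atoms are numbered as in eudesmane (C1–C10 in the decalin, C11 on C7, C14 on C10, C15 on C4), and the acyl-stabilised ylide of step 3 is taken as a purchasable reagent.

**Step 1**
Reactants: 1 methyl 4-oxobutanoate; 2 tributyl(2-methylprop-2-en-1-yl)stannane
Product: 4 (5R)-5-(2-methylprop-2-en-1-yl)oxolan-2-one, via hydroxy ester 3 (not isolated)
Conditions: (S)-BINOL (10 mol%), Ti(OiPr)4 (10 mol%), 4 Å MS, CH2Cl2, −20 °C; aq. NaHCO3; then TsOH·H2O (cat.), CH2Cl2, rt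
Reagents that add atoms: none
Why: Keck asymmetric allylation with the methallylstannane; the BINOL–titanium catalyst made from (S)-BINOL should give the (R)-carbinol (C8), as with other unbranched aliphatic aldehydes, and the γ-hydroxy ester then lactonises under acid catalysis.

**Step 2**
Reactants: 4 (5R)-5-(2-methylprop-2-en-1-yl)oxolan-2-one
Product: 5 (5R)-5-(2-methylprop-2-en-1-yl)oxolan-2-ol (both anomers)
Conditions: i-Bu2AlH (1.1 equiv), CH2Cl2, −78 °C; aq. sodium potassium tartrate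
Reagents that add atoms: none
Why: Partial reduction of the γ-lactone at low temperature stops at the lactol, the masked C5 aldehyde; C8 is not touched.

**Step 3**
Reactants: 5 (5R)-5-(2-methylprop-2-en-1-yl)oxolan-2-ol; 6 3-(triphenyl-λ5-phosphanylidene)butan-2-one
Product: 7 (3E,7R)-7-hydroxy-3,9-dimethyldeca-3,9-dien-2-one
Conditions: toluene, 90 °C
Reagents that add atoms: none
Why: Wittig olefination of the open hydroxy aldehyde form of the lactol with the acyl-stabilised α-methyl ylide, which should give the E trisubstituted enone (C4=C5) that the diene needs.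

**Step 4**
Reactants: 7 (3E,7R)-7-hydroxy-3,9-dimethyldeca-3,9-dien-2-one
Product: 8 (3E,7R)-7-[(tert-butyldimethylsilyl)oxy]-3,9-dimethyldeca-3,9-dien-2-one
Conditions: t-BuMe2SiCl, imidazole, DMF, rt
Reagents that add atoms: tert-butyl(chloro)dimethylsilane CC(C)(C)[Si](C)(C)Cl
Why: Silylation of the only hydroxyl group gives the bulky ether that will hold C8 equatorial in the cycloaddition and masks the later C8 ketone.

**Step 5**
Reactants: 8 (3E,7R)-7-[(tert-butyldimethylsilyl)oxy]-3,9-dimethyldeca-3,9-dien-2-one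
Product: 10 (3E,7R)-7-[(tert-butyldimethylsilyl)oxy]-3,9-dimethyl-2-[(trimethylsilyl)oxy]deca-1,3,9-triene, via lithium dienolate 9 (not isolated)
Conditions: LiN(i-Pr)2 (1.1 equiv), THF, −78 °C; Me3SiCl, Et3N, −78 to 0 °C; pentane, filtration
Reagents that add atoms: chlorotrimethylsilane C[Si](C)(C)Cl
Why: Kinetic deprotonation of the methyl ketone at its methyl group (C2) and O-silylation of the cross-conjugated dienolate give the 2-silyloxydiene with the C4=C5 geometry unchanged.

**Step 6**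
Reactants: 10 (3E,7R)-7-[(tert-butyldimethylsilyl)oxy]-3,9-dimethyl-2-[(trimethylsilyl)oxy]deca-1,3,9-triene
Product: 11 (4aR,6R,8aR)-6-[(tert-butyldimethylsilyl)oxy]-1,4a-dimethyl-2-[(trimethylsilyl)oxy]-3,4,4a,5,6,7,8,8a-octahydronaphthalene
Conditions: toluene (0.01 M), N,O-bis(trimethylsilyl)acetamide (0.2 equiv), BHT (cat.), sealed tube, 190 °C
Reagents that add atoms: none
Why: Thermal type 1 intramolecular Diels–Alder reaction (concerted, suprafacial on both partners) between the 2-silyloxydiene C2=C3–C4=C5 and the isopropenyl dienophile C10=C1; the closest known reaction type is the uncatalysed cyclisation of 1,7,9-decatrienes that carry a methyl group on the internal dienophile carbon, a known route to angularly methylated trans-octalins. The four-atom tether C6–C9 allows only the fused mode, so C1–C2 and C5–C10 are formed: ring A is closed as the cycloadduct cyclohexene and ring B as the tether ring through the C5–C10 bond. C5 and C10 are set together; the E diene holds the tether exo at C5, and with the tether in a chair the C10 methyl takes the axial site and C9 the equatorial one, which gives the trans fusion (10β-methyl anti to 5α-H). The face is fixed by the C8 stereocentre, whose silyloxy group must sit equatorial because the axial site would be 1,3-diaxial to the C10 methyl, so that 8R gives 4aR,8aR. The step needs trans over cis fusion and a clean relay from C8; the angular methyl and the bulky silyl ether should secure both, and no Lewis acid or activating group is needed. The adduct carries the C3=C4 silyl enol ether, the handle for both ring A oxygens.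

**Step 7**
Reactants: 11 (4aR,6R,8aR)-6-[(tert-butyldimethylsilyl)oxy]-1,4a-dimethyl-2-[(trimethylsilyl)oxy]-3,4,4a,5,6,7,8,8a-octahydronaphthalene
Product: 14 (1S,2S,4aR,6R,8aR)-6-[(tert-butyldimethylsilyl)oxy]-1,4a-dimethyldecahydronaphthalene-1,2-diol, via alkylborane 12 (not isolated), via silyl ether 13 (not isolated)
Conditions: BH3·THF (1.5 equiv), THF, 0 °C to rt; NaOH, H2O2, 0 °C to rt; then K2CO3, MeOH, rt
Reagents that add atoms: hydrogen peroxide OO
Why: Hydroboration–oxidation of the silyl enol ether: boron adds to C4 (β to oxygen) and hydrogen to C3 in a syn fashion from the α face, anti to the axial C10 methyl, and oxidation with retention gives the 4α tertiary alcohol trans to the 3β oxygen, whose trimethylsilyl group is lost in the basic methanol treatment.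

**Step 8**
Reactants: 15 (2E)-2-methylbut-2-en-1-ol
Product: 16 [(2R,3R)-2,3-dimethyloxiran-2-yl]methanol
Conditions: Ti(OiPr)4 (10 mol%), D-(−)-diisopropyl tartrate (12 mol%), t-BuOOH (2 equiv), 4 Å MS, CH2Cl2, −20 °C
Reagents that add atoms: tert-butyl hydroperoxide CC(C)(C)OO
Why: Sharpless asymmetric epoxidation; with D-(−)-tartrate the E allylic alcohol should give the (2R,3R)-epoxy alcohol, the alkene geometry being kept in the epoxide.

**Step 9**
Reactants: 16 [(2R,3R)-2,3-dimethyloxiran-2-yl]methanol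
Product: 17 (2S,3R)-2,3-dimethyloxirane-2-carboxylic acid
Conditions: TEMPO (7 mol%), NaOCl (2 mol%), NaClO2 (2 equiv), MeCN/phosphate buffer (pH 6.7), 35 °C
Reagents that add atoms: sodium chlorite [Na+].[O-]Cl=O
Why: Nitroxyl-catalysed oxidation of the primary alcohol through the aldehyde to the acid with chlorite as terminal oxidant, under buffered conditions that leave the epoxide and both stereocentres intact (the C2 descriptor changes only by priority).

**Step 10**
Reactants: 14 (1S,2S,4aR,6R,8aR)-6-[(tert-butyldimethylsilyl)oxy]-1,4a-dimethyldecahydronaphthalene-1,2-diol; 17 (2S,3R)-2,3-dimethyloxirane-2-carboxylic acid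
Product: 19 (1S,2S,4aR,6R,8aR)-6-[(tert-butyldimethylsilyl)oxy]-1-hydroxy-1,4a-dimethyldecahydronaphthalen-2-yl (2S,3R)-2,3-dimethyloxirane-2-carboxylate, via mixed anhydride 18 (not isolated)
Conditions: 17, 2,4,6-Cl3C6H2COCl, Et3N, toluene, rt; then 14, DMAP (2 equiv), toluene, 40 °C
Reagents that add atoms: none
Why: Yamaguchi esterification: the mixed anhydride acylates the secondary 3β-hydroxyl and leaves the tertiary C4 hydroxyl, with retention at C3 and at both epoxide carbons.

**Step 11**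
Reactants: 19 (1S,2S,4aR,6R,8aR)-6-[(tert-butyldimethylsilyl)oxy]-1-hydroxy-1,4a-dimethyldecahydronaphthalen-2-yl (2S,3R)-2,3-dimethyloxirane-2-carboxylate
Product: 20 (1S,2S,4aR,6R,8aR)-1-(acetyloxy)-6-[(tert-butyldimethylsilyl)oxy]-1,4a-dimethyldecahydronaphthalen-2-yl (2S,3R)-2,3-dimethyloxirane-2-carboxylate
Conditions: Ac2O (10 equiv), DMAP (2 equiv), Et3N, CH2Cl2, 40 °C
Reagents that add atoms: acetic anhydride CC(=O)OC(C)=O
Why: DMAP-catalysed acetylation of the remaining tertiary 4α-hydroxyl; because C3 already carries the hindered ester, no acyl shift to a more stable position can occur.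

**Step 12**
Reactants: 20 (1S,2S,4aR,6R,8aR)-1-(acetyloxy)-6-[(tert-butyldimethylsilyl)oxy]-1,4a-dimethyldecahydronaphthalen-2-yl (2S,3R)-2,3-dimethyloxirane-2-carboxylate
Product: 21 (1S,2S,4aR,6R,8aR)-1-(acetyloxy)-6-hydroxy-1,4a-dimethyldecahydronaphthalen-2-yl (2S,3R)-2,3-dimethyloxirane-2-carboxylate
Conditions: HF·pyridine, pyridine, THF, 0 °C to rt
Reagents that add atoms: none
Why: Buffered fluoride cleavage of the secondary silyl ether under non-basic conditions, which the epoxy ester and the tertiary acetate should tolerate.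

**Step 13**
Reactants: 21 (1S,2S,4aR,6R,8aR)-1-(acetyloxy)-6-hydroxy-1,4a-dimethyldecahydronaphthalen-2-yl (2S,3R)-2,3-dimethyloxirane-2-carboxylate
Product: 22 (1S,2S,4aR,8aR)-1-(acetyloxy)-1,4a-dimethyl-6-oxodecahydronaphthalen-2-yl (2S,3R)-2,3-dimethyloxirane-2-carboxylate
Conditions: Dess–Martin periodinane, NaHCO3, CH2Cl2, 0 °C to rt
Reagents that add atoms: none
Why: Dess–Martin oxidation of the only free hydroxyl removes the temporary C8 stereocentre and gives the ring B ketone under neutral buffered conditions.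

**Step 14**
Reactants: 22 (1S,2S,4aR,8aR)-1-(acetyloxy)-1,4a-dimethyl-6-oxodecahydronaphthalen-2-yl (2S,3R)-2,3-dimethyloxirane-2-carboxylate
Product: 24 (1S,2S,4aR,8aR)-1-(acetyloxy)-7-(2-hydroxypropan-2-yl)-1,4a-dimethyl-6-oxodecahydronaphthalen-2-yl (2S,3R)-2,3-dimethyloxirane-2-carboxylate (C7 epimers), via lithium enolate 23 (not isolated)
Conditions: LiN(i-Pr)2 (1.05 equiv), THF, −78 °C; acetone (5 equiv), −78 °C; aq. NH4Cl
Reagents that add atoms: acetone CC(C)=O
Why: Kinetic enolisation towards C7, the α-position away from the quaternary C10, and aldol addition to acetone at low temperature, where the ketone should be deprotonated faster than the acetate; the C7 configuration is lost in the next step.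

**Step 15**
Reactants: 24 (1S,2S,4aR,8aR)-1-(acetyloxy)-7-(2-hydroxypropan-2-yl)-1,4a-dimethyl-6-oxodecahydronaphthalen-2-yl (2S,3R)-2,3-dimethyloxirane-2-carboxylate
Product: 26 (1S,2S,4aR,8aR)-1-(acetyloxy)-1,4a-dimethyl-6-oxo-7-(propan-2-ylidene)decahydronaphthalen-2-yl (2S,3R)-2,3-dimethyloxirane-2-carboxylate, via mesylate 25 (not isolated)
Conditions: MsCl, Et3N, DMAP (cat.), CH2Cl2, 0 °C; then DBU, rt
Reagents that add atoms: none
Why: Mesylation of the tertiary aldol hydroxyl and E1cB elimination through the C7 enolate give the conjugated s-cis isopropylidene ketone.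

**Step 16**
Reactants: 26 (1S,2S,4aR,8aR)-1-(acetyloxy)-1,4a-dimethyl-6-oxo-7-(propan-2-ylidene)decahydronaphthalen-2-yl (2S,3R)-2,3-dimethyloxirane-2-carboxylate
Product: 27 (1S,2S,4aR,8aR)-1-(acetyloxy)-1,4a-dimethyl-6-oxo-7-(propan-2-ylidene)decahydronaphthalen-2-yl (2R,3S)-3-chloro-2-hydroxy-2-methylbutanoate
Conditions: HCl (4 M in 1,4-dioxane, 1.5 equiv), CH2Cl2, 0 °C
Reagents that add atoms: hydrogen chloride Cl
Why: Acid-mediated opening of the glycidic ester: chloride attacks C3 of the side chain by SN2 with inversion, the fully substituted C2 being deactivated by the ester, which gives the (2R,3S) chlorohydrin before the acid-sensitive tertiary allylic alcohol is made.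

**Step 17**
Reactants: 27 (1S,2S,4aR,8aR)-1-(acetyloxy)-1,4a-dimethyl-6-oxo-7-(propan-2-ylidene)decahydronaphthalen-2-yl (2R,3S)-3-chloro-2-hydroxy-2-methylbutanoate
Product: 29 (1S,2S,4aR,8aR)-1-(acetyloxy)-7-(2-hydroxypropan-2-yl)-1,4a-dimethyl-6-oxo-1,2,3,4,4a,5,6,8a-octahydronaphthalen-2-yl (2R,3S)-3-chloro-2-hydroxy-2-methylbutanoate (CNP0119872.1), via hydroperoxide 28 (not isolated)
Conditions: O2, visible light, tetraphenylporphyrin (1 mol%), CH2Cl2, 0 °C; then PPh3, rt
Reagents that add atoms: dioxygen O=O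
Why: Schenck ene reaction of the s-cis enone with singlet oxygen: hydrogen is taken from C6, the alkyl group geminal to the carbonyl on C7 (the usual regiochemistry of α,β-unsaturated carbonyl compounds), so that the double bond moves to C6=C7 and oxygen enters at C11, and triphenylphosphine reduces the tertiary hydroperoxide; no stereocentre is formed and C5 is not touched.

**Compound list**
1 | methyl 4-oxobutanoate | COC(=O)CCC=O | starting material
2 | tributyl(2-methylprop-2-en-1-yl)stannane | CC(=C)C[Sn](CCCC)(CCCC)CCCC | starting material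
3 | methyl (4R)-4-hydroxy-6-methylhept-6-enoate | COC(=O)CC[C@@H](O)CC(C)=C | intermediate (not isolated)
4 | (5R)-5-(2-methylprop-2-en-1-yl)oxolan-2-one | O=C1CC[C@H](CC(C)=C)O1 | intermediate
5 | (5R)-5-(2-methylprop-2-en-1-yl)oxolan-2-ol (both anomers) | OC1CC[C@H](CC(C)=C)O1 | intermediate
6 | 3-(triphenyl-λ5-phosphanylidene)butan-2-one | CC(=O)C(C)=P(c1ccccc1)(c1ccccc1)c1ccccc1 | starting material
7 | (3E,7R)-7-hydroxy-3,9-dimethyldeca-3,9-dien-2-one | CC(=O)/C(C)=C/CC[C@@H](O)CC(C)=C | intermediate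
8 | (3E,7R)-7-[(tert-butyldimethylsilyl)oxy]-3,9-dimethyldeca-3,9-dien-2-one | CC(=O)/C(C)=C/CC[C@@H](O[Si](C)(C)C(C)(C)C)CC(C)=C | intermediate
9 | lithium (3E,7R)-7-[(tert-butyldimethylsilyl)oxy]-3,9-dimethyldeca-1,3,9-trien-2-olate | [Li]OC(=C)/C(C)=C/CC[C@@H](O[Si](C)(C)C(C)(C)C)CC(C)=C | intermediate (not isolated)
10 | (3E,7R)-7-[(tert-butyldimethylsilyl)oxy]-3,9-dimethyl-2-[(trimethylsilyl)oxy]deca-1,3,9-triene | C=C(O[Si](C)(C)C)/C(C)=C/CC[C@@H](O[Si](C)(C)C(C)(C)C)CC(C)=C | intermediate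
11 | (4aR,6R,8aR)-6-[(tert-butyldimethylsilyl)oxy]-1,4a-dimethyl-2-[(trimethylsilyl)oxy]-3,4,4a,5,6,7,8,8a-octahydronaphthalene | CC1=C(O[Si](C)(C)C)CC[C@]2(C)C[C@H](O[Si](C)(C)C(C)(C)C)CC[C@H]21 | intermediate
12 | alkylborane from 11 (BH2 on the α face of C4, H on the α face of C3; 4a-methyl β, 8a-H α, 6-silyloxy α) | C[C@@]1(B)[C@@H](O[Si](C)(C)C)CC[C@]2(C)C[C@H](O[Si](C)(C)C(C)(C)C)CC[C@H]21 | intermediate (not isolated)
13 | (1S,2S,4aR,6R,8aR)-6-[(tert-butyldimethylsilyl)oxy]-1,4a-dimethyl-2-[(trimethylsilyl)oxy]decahydronaphthalen-1-ol | C[C@@]1(O)[C@@H](O[Si](C)(C)C)CC[C@]2(C)C[C@H](O[Si](C)(C)C(C)(C)C)CC[C@H]21 | intermediate (not isolated)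
14 | (1S,2S,4aR,6R,8aR)-6-[(tert-butyldimethylsilyl)oxy]-1,4a-dimethyldecahydronaphthalene-1,2-diol | C[C@@]1(O)[C@@H](O)CC[C@]2(C)C[C@H](O[Si](C)(C)C(C)(C)C)CC[C@H]21 | intermediate
15 | (2E)-2-methylbut-2-en-1-ol | C/C=C(\C)CO | starting material
16 | [(2R,3R)-2,3-dimethyloxiran-2-yl]methanol | C[C@H]1O[C@]1(C)CO | intermediate
17 | (2S,3R)-2,3-dimethyloxirane-2-carboxylic acid | C[C@H]1O[C@]1(C)C(=O)O | intermediate
18 | (2S,3R)-2,3-dimethyloxirane-2-carboxylic 2,4,6-trichlorobenzoic anhydride | C[C@H]1O[C@]1(C)C(=O)OC(=O)c1c(Cl)cc(Cl)cc1Cl | intermediate (not isolated)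
19 | (1S,2S,4aR,6R,8aR)-6-[(tert-butyldimethylsilyl)oxy]-1-hydroxy-1,4a-dimethyldecahydronaphthalen-2-yl (2S,3R)-2,3-dimethyloxirane-2-carboxylate | C[C@@]1(O)[C@@H](OC(=O)[C@@]2(C)O[C@@H]2C)CC[C@]3(C)C[C@H](O[Si](C)(C)C(C)(C)C)CC[C@H]31 | intermediate
20 | (1S,2S,4aR,6R,8aR)-1-(acetyloxy)-6-[(tert-butyldimethylsilyl)oxy]-1,4a-dimethyldecahydronaphthalen-2-yl (2S,3R)-2,3-dimethyloxirane-2-carboxylate | CC(=O)O[C@]1(C)[C@@H](OC(=O)[C@@]2(C)O[C@@H]2C)CC[C@]3(C)C[C@H](O[Si](C)(C)C(C)(C)C)CC[C@H]31 | intermediate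
21 | (1S,2S,4aR,6R,8aR)-1-(acetyloxy)-6-hydroxy-1,4a-dimethyldecahydronaphthalen-2-yl (2S,3R)-2,3-dimethyloxirane-2-carboxylate | CC(=O)O[C@]1(C)[C@@H](OC(=O)[C@@]2(C)O[C@@H]2C)CC[C@]3(C)C[C@H](O)CC[C@H]31 | intermediate
22 | (1S,2S,4aR,8aR)-1-(acetyloxy)-1,4a-dimethyl-6-oxodecahydronaphthalen-2-yl (2S,3R)-2,3-dimethyloxirane-2-carboxylate | CC(=O)O[C@]1(C)[C@@H](OC(=O)[C@@]2(C)O[C@@H]2C)CC[C@]3(C)CC(=O)CC[C@H]31 | intermediate
23 | lithium enolate of 22 (C7=C8 enolate of the ring B ketone) | CC(=O)O[C@]1(C)[C@@H](OC(=O)[C@@]2(C)O[C@@H]2C)CC[C@]3(C)CC(O[Li])=CC[C@H]31 | intermediate (not isolated)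
24 | (1S,2S,4aR,8aR)-1-(acetyloxy)-7-(2-hydroxypropan-2-yl)-1,4a-dimethyl-6-oxodecahydronaphthalen-2-yl (2S,3R)-2,3-dimethyloxirane-2-carboxylate (C7 epimers) | CC(=O)O[C@]1(C)[C@@H](OC(=O)[C@@]2(C)O[C@@H]2C)CC[C@]3(C)CC(=O)C(C(C)(C)O)C[C@H]31 | intermediate
25 | (1S,2S,4aR,8aR)-1-(acetyloxy)-7-{2-[(methanesulfonyl)oxy]propan-2-yl}-1,4a-dimethyl-6-oxodecahydronaphthalen-2-yl (2S,3R)-2,3-dimethyloxirane-2-carboxylate (C7 epimers) | CC(=O)O[C@]1(C)[C@@H](OC(=O)[C@@]2(C)O[C@@H]2C)CC[C@]3(C)CC(=O)C(C(C)(C)OS(C)(=O)=O)C[C@H]31 | intermediate (not isolated)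
26 | (1S,2S,4aR,8aR)-1-(acetyloxy)-1,4a-dimethyl-6-oxo-7-(propan-2-ylidene)decahydronaphthalen-2-yl (2S,3R)-2,3-dimethyloxirane-2-carboxylate | CC(=O)O[C@]1(C)[C@@H](OC(=O)[C@@]2(C)O[C@@H]2C)CC[C@]3(C)CC(=O)C(=C(C)C)C[C@H]31 | intermediate
27 | (1S,2S,4aR,8aR)-1-(acetyloxy)-1,4a-dimethyl-6-oxo-7-(propan-2-ylidene)decahydronaphthalen-2-yl (2R,3S)-3-chloro-2-hydroxy-2-methylbutanoate | CC(=O)O[C@]1(C)[C@@H](OC(=O)[C@@](C)(O)[C@H](C)Cl)CC[C@]2(C)CC(=O)C(=C(C)C)C[C@H]21 | intermediate
28 | (1S,2S,4aR,8aR)-1-(acetyloxy)-7-(2-hydroperoxypropan-2-yl)-1,4a-dimethyl-6-oxo-1,2,3,4,4a,5,6,8a-octahydronaphthalen-2-yl (2R,3S)-3-chloro-2-hydroxy-2-methylbutanoate | CC(=O)O[C@]1(C)[C@@H](OC(=O)[C@@](C)(O)[C@H](C)Cl)CC[C@]2(C)CC(=O)C(C(C)(C)OO)=C[C@H]21 | intermediate (not isolated)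
29 | (1S,2S,4aR,8aR)-1-(acetyloxy)-7-(2-hydroxypropan-2-yl)-1,4a-dimethyl-6-oxo-1,2,3,4,4a,5,6,8a-octahydronaphthalen-2-yl (2R,3S)-3-chloro-2-hydroxy-2-methylbutanoate | CC(=O)O[C@]1(C)[C@@H](OC(=O)[C@@](C)(O)[C@H](C)Cl)CC[C@]2(C)CC(=O)C(C(C)(C)O)=C[C@H]21 | target

**Count and risks**
Total step count: 17 (15 in the main line, 2 for the epoxy acid). Longest linear sequence: 15 steps (steps 1–7 and 10–17).

Step 6 (cycloaddition). The temperature that an unactivated dienophile needs could bring ene side reactions, loss of the silyl dienol ether, or too little trans or facial selectivity. The fallback would close ring B first by a radical conjugate addition and ring A afterwards by an aldol condensation. It would set out from enone 8. mCPBA would epoxidise the isolated 1,1-disubstituted alkene to (3E,7R)-7-[(tert-butyldimethylsilyl)oxy]-3-methyl-8-(2-methyloxiran-2-yl)oct-3-en-2-one F1. Cp2TiCl (made from Cp2TiCl2 and Zn) would open the epoxide to the tertiary C10 radical (Nugent–RajanBabu cyclisation); 6-exo addition to the enone carbon C5, through a chair with the silyloxy group, the enone arm and the CH2O–titanium group equatorial, should give 3-[(1S,2R,4R)-4-[(tert-butyldimethylsilyl)oxy]-2-(hydroxymethyl)-2-methylcyclohexyl]butan-2-one F2. Dess–Martin oxidation would give (1R,2S,5R)-5-[(tert-butyldimethylsilyl)oxy]-1-methyl-2-(3-oxobutan-2-yl)cyclohexane-1-carbaldehyde F3, and aldol condensation (KOH, MeOH) would give (4aS,6R,8aS)-6-[(tert-butyldimethylsilyl)oxy]-1,4a-dimethyl-4a,5,6,7,8,8a-hexahydronaphthalen-2(1H)-one F4. Hydrogenation (H2, 10% Pd/C) would give (4aR,6R,8aS)-6-[(tert-butyldimethylsilyl)oxy]-1,4a-dimethyl-3,4,4a,5,6,7,8,8a-octahydronaphthalen-2(1H)-one F5, and silylation under equilibrating conditions (Me3SiCl, NaI, Et3N, MeCN) would come back to the route at 11.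

Step 17 (photooxygenation). The electron-poor enone could react slowly with singlet oxygen, or hydrogen could be taken from the isopropylidene methyl groups instead of C6. The fallback would introduce the side chain and the double bond through selenium, setting out from ketone 22. LiN(i-Pr)2 and PhSeCl would give (1S,2S,4aR,8aR)-1-(acetyloxy)-1,4a-dimethyl-6-oxo-7-(phenylselanyl)decahydronaphthalen-2-yl (2S,3R)-2,3-dimethyloxirane-2-carboxylate F8. A second deprotonation at the selenium-bearing C7 and aldol addition to acetone would give (1S,2S,4aR,8aR)-1-(acetyloxy)-7-(2-hydroxypropan-2-yl)-1,4a-dimethyl-6-oxo-7-(phenylselanyl)decahydronaphthalen-2-yl (2S,3R)-2,3-dimethyloxirane-2-carboxylate F9. Oxidation with H2O2 and pyridine and syn elimination of the selenoxide towards C6 would give (1S,2S,4aR,8aR)-1-(acetyloxy)-7-(2-hydroxypropan-2-yl)-1,4a-dimethyl-6-oxo-1,2,3,4,4a,5,6,8a-octahydronaphthalen-2-yl (2S,3R)-2,3-dimethyloxirane-2-carboxylate F10. Opening of the epoxide with HCl as in step 16 would come back at 29.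

Step 11 (tertiary acetylation). Acylation of the hindered tertiary hydroxyl could stall, or forcing conditions could damage the epoxy ester. The fallback would make the C4–O bond as the acetate by oxidation, setting out from silyl enol ether 11. Pb(OAc)4 (CH2Cl2, 0 °C) would acetoxylate C4 from the α face to give (1S,4aR,6R,8aR)-6-[(tert-butyldimethylsilyl)oxy]-1,4a-dimethyl-2-oxodecahydronaphthalen-1-yl acetate F6. NaBH4 (MeOH, −78 °C) would deliver hydride axially to give the equatorial alcohol (1S,2S,4aR,6R,8aR)-6-[(tert-butyldimethylsilyl)oxy]-2-hydroxy-1,4a-dimethyldecahydronaphthalen-1-yl acetate F7. Yamaguchi esterification with 17 would come back at 20.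

**Further compounds**
F1 | step 6 | (3E,7R)-7-[(tert-butyldimethylsilyl)oxy]-3-methyl-8-(2-methyloxiran-2-yl)oct-3-en-2-one (epoxide epimers) | CC(=O)/C(C)=C/CC[C@@H](O[Si](C)(C)C(C)(C)C)CC1(C)CO1
F2 | step 6 | 3-[(1S,2R,4R)-4-[(tert-butyldimethylsilyl)oxy]-2-(hydroxymethyl)-2-methylcyclohexyl]butan-2-one (side-chain epimers) | CC(=O)C(C)[C@@H]1CC[C@@H](O[Si](C)(C)C(C)(C)C)C[C@@]1(C)CO
F3 | step 6 | (1R,2S,5R)-5-[(tert-butyldimethylsilyl)oxy]-1-methyl-2-(3-oxobutan-2-yl)cyclohexane-1-carbaldehyde (side-chain epimers) | CC(=O)C(C)[C@@H]1CC[C@@H](O[Si](C)(C)C(C)(C)C)C[C@@]1(C)C=O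
F4 | step 6 | (4aS,6R,8aS)-6-[(tert-butyldimethylsilyl)oxy]-1,4a-dimethyl-4a,5,6,7,8,8a-hexahydronaphthalen-2(1H)-one (C1 epimers) | CC1C(=O)C=C[C@]2(C)C[C@H](O[Si](C)(C)C(C)(C)C)CC[C@H]21
F5 | step 6 | (4aR,6R,8aS)-6-[(tert-butyldimethylsilyl)oxy]-1,4a-dimethyl-3,4,4a,5,6,7,8,8a-octahydronaphthalen-2(1H)-one (C1 epimers) | CC1C(=O)CC[C@]2(C)C[C@H](O[Si](C)(C)C(C)(C)C)CC[C@H]21
F6 | step 11 | (1S,4aR,6R,8aR)-6-[(tert-butyldimethylsilyl)oxy]-1,4a-dimethyl-2-oxodecahydronaphthalen-1-yl acetate | CC(=O)O[C@]1(C)C(=O)CC[C@]2(C)C[C@H](O[Si](C)(C)C(C)(C)C)CC[C@H]21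
F7 | step 11 | (1S,2S,4aR,6R,8aR)-6-[(tert-butyldimethylsilyl)oxy]-2-hydroxy-1,4a-dimethyldecahydronaphthalen-1-yl acetate | CC(=O)O[C@]1(C)[C@@H](O)CC[C@]2(C)C[C@H](O[Si](C)(C)C(C)(C)C)CC[C@H]21
F8 | step 17 | (1S,2S,4aR,8aR)-1-(acetyloxy)-1,4a-dimethyl-6-oxo-7-(phenylselanyl)decahydronaphthalen-2-yl (2S,3R)-2,3-dimethyloxirane-2-carboxylate (C7 epimers) | CC(=O)O[C@]1(C)[C@@H](OC(=O)[C@@]2(C)O[C@@H]2C)CC[C@]3(C)CC(=O)C([Se]c4ccccc4)C[C@H]31
F9 | step 17 | (1S,2S,4aR,8aR)-1-(acetyloxy)-7-(2-hydroxypropan-2-yl)-1,4a-dimethyl-6-oxo-7-(phenylselanyl)decahydronaphthalen-2-yl (2S,3R)-2,3-dimethyloxirane-2-carboxylate (C7 epimers) | CC(=O)O[C@]1(C)[C@@H](OC(=O)[C@@]2(C)O[C@@H]2C)CC[C@]3(C)CC(=O)C([Se]c4ccccc4)(C(C)(C)O)C[C@H]31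
F10 | step 17 | (1S,2S,4aR,8aR)-1-(acetyloxy)-7-(2-hydroxypropan-2-yl)-1,4a-dimethyl-6-oxo-1,2,3,4,4a,5,6,8a-octahydronaphthalen-2-yl (2S,3R)-2,3-dimethyloxirane-2-carboxylate | CC(=O)O[C@]1(C)[C@@H](OC(=O)[C@@]2(C)O[C@@H]2C)CC[C@]3(C)CC(=O)C(C(C)(C)O)=C[C@H]31
A1 | direct plan | (4R)-2,4-dimethyl-4-(prop-2-en-1-yl)cyclohex-2-en-1-one | CC1=C[C@@](C)(CC=C)CCC1=O
A2 | direct plan | 2-[(1R,2R)-1,3-dimethyl-2-{3-methyl-3-[(triethylsilyl)oxy]but-1-yn-1-yl}cyclohex-3-en-1-yl]acetaldehyde | CC[Si](CC)(CC)OC(C)(C)C#C[C@H]1C(C)=CCC[C@]1(C)CC=O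
A3 | direct plan | (4aR,8aR)-5,8a-dimethyl-3-{2-[(triethylsilyl)oxy]propan-2-yl}-4a,7,8,8a-tetrahydronaphthalen-2(1H)-one | CC1=CCC[C@]2(C)CC(=O)C(C(C)(C)O[Si](CC)(CC)CC)=C[C@H]21
A4 | direct plan | (4aR,5S,6R,8aR)-5,6-dihydroxy-5,8a-dimethyl-3-{2-[(triethylsilyl)oxy]propan-2-yl}-4a,5,6,7,8,8a-hexahydronaphthalen-2(1H)-one | C[C@@]1(O)[C@H](O)CC[C@]2(C)CC(=O)C(C(C)(C)O[Si](CC)(CC)CC)=C[C@H]21
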